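**Plan**

1. Ring A is numbered as in the bibenzyl: C1 carries the CH2CH2Ar chain, C2 the 4-hydroxybenzyl group, C3 the OMe, C5 the OH. The retrosynthesis first cuts three O–benzyl bonds and the O–Me bond, then the C2–CH2 bond of the diarylmethane, then ring A itself into an enone and malonate.
2. Enabling feature: ring A is a 1,3-dioxygenated benzene, so it is a latent cyclohexane-1,3-dione. C2 lies next to C3 only and not between the two oxygens, so it maps onto the α′-carbon (C6) of a 3-alkoxycyclohex-2-enone whose carbonyl becomes C3–OMe and whose enol-ether oxygen becomes C5–OH.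
3. The benzylic carbon with its 4-oxyphenyl ring is the carbonyl carbon of 4-(benzyloxy)benzaldehyde. Its aldehyde oxidation level pays for the aromatization, so no oxidant is needed.
4. Forward: aryl iodide + allyl alcohol → 3-arylpropanal → enone → 5-substituted cyclohexane-1,3-dione (ring A, not yet aromatic) → benzyl vinylogous ester → α′-aldol → dehydration/isoaromatization (ring A becomes aromatic) → O-methylation → global hydrogenolysis.
5. Stereochemistry: the target has no stereocentre. The centres of the intermediates arise without control and are erased when ring A aromatizes.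

Key step: step 5

Remark: intermediates 7–9, 12 and 14–16 are racemic or diastereomer mixtures; their SMILES carry no configuration except the E double bonds of 5 and 16.

**Step 1**
Reactants: 1 1-(benzyloxy)-2-iodobenzene; 2 prop-2-en-1-ol (allyl alcohol)
Product: 3 3-[2-(benzyloxy)phenyl]propanal
Conditions: Pd(OAc)2 (3 mol%), Bu4NCl, NaHCO3, DMF, 40 °C
Reagents that add atoms: none
Why: Mizoroki–Heck arylation of allyl alcohol under ligand-free phase-transfer conditions; the aryl group should add to the terminal carbon and β-hydride elimination toward the carbinol carbon gives an enol that tautomerizes to the aldehyde.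

**Step 2**
Reactants: 3 3-[2-(benzyloxy)phenyl]propanal; 4 1-(triphenyl-λ5-phosphanylidene)propan-2-one
Product: 5 (3E)-6-[2-(benzyloxy)phenyl]hex-3-en-2-one
Conditions: CH2Cl2, 40 °C
Reagents that add atoms: none
Why: Wittig olefination with a stabilized acyl ylide, which should give the E-enone at an unhindered aliphatic aldehyde.

**Step 3**
Reactants: 5 (3E)-6-[2-(benzyloxy)phenyl]hex-3-en-2-one; 6 dimethyl malonate
Product: 10 5-{2-[2-(benzyloxy)phenyl]ethyl}cyclohexane-1,3-dione, via Michael adduct 7 (not isolated), via cyclic keto ester 8 (not isolated), via keto acid 9 (not isolated)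
Conditions: NaOMe, MeOH, reflux; 2 M NaOH, reflux; then HCl to pH 1, 80 °C
Reagents that add atoms: none
Why: Michael addition of the malonate anion to the enone, intramolecular Claisen (Dieckmann-type) condensation of the methyl ketone onto a malonate ester, then saponification and decarboxylation of the β-keto acid, the classical route to 5-substituted cyclohexane-1,3-diones; 7–9 are formed racemic.

**Step 4**
Reactants: 10 5-{2-[2-(benzyloxy)phenyl]ethyl}cyclohexane-1,3-dione; 11 benzyl alcohol
Product: 12 3-(benzyloxy)-5-{2-[2-(benzyloxy)phenyl]ethyl}cyclohex-2-en-1-one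
Conditions: BnOH (2 equiv), TsOH·H2O (5 mol%), toluene, reflux, Dean–Stark
Reagents that add atoms: none
Why: acid-catalysed enol etherification of a cyclic 1,3-dione with azeotropic removal of water (vinylogous ester formation); 10 is symmetric, so only one regioisomer can form, and this step differentiates the two ring-A oxygens.

**Step 5**
Reactants: 12 3-(benzyloxy)-5-{2-[2-(benzyloxy)phenyl]ethyl}cyclohex-2-en-1-one; 13 4-(benzyloxy)benzaldehyde
Product: 15 3-(benzyloxy)-5-{2-[2-(benzyloxy)phenyl]ethyl}-6-{[4-(benzyloxy)phenyl](hydroxy)methyl}cyclohex-2-en-1-one (diastereomer mixture), via lithium dienolate 14 (not isolated)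
Conditions: LDA (1.1 equiv), THF, −78 °C; then 13, THF, −78 °C; AcOH quench at −78 °C
Reagents that add atoms: lithium diisopropylamide, CC(C)N([Li])C(C)C (supplies only the lithium of intermediate 14; none of its atoms other than hydrogen remains in 15)
Why: LDA removes a C6 (α′) proton of vinylogous ester 12 under kinetic control to give the cross-conjugated lithium dienolate 14, which adds through C6 to the non-enolizable aldehyde 13 by way of a closed six-membered lithium-chelated transition state; the new C6–CH(OH)Ar bond is the ring-A-to-benzylic-carbon bond of the target. The closest known reaction type is the Stork–Danheiser α′-functionalization of 3-alkoxycyclohex-2-enones, used here in its crossed-aldol form. No ring is closed in this step. Two stereocentres (C6 and the carbinol carbon) are created, C6 probably trans to the C5 side chain for steric reasons and the carbinol centre without useful control, which is acceptable because C5, C6 and the carbinol centre are all erased in step 6. The selectivity needed is regiochemical (C6 against C2 and C4 of the 1,3-dioxygenated ring) and is secured by the substrate: the benzyl enol ether ties up one oxygen, so that only the carbon flanked by the free carbonyl (the future C–OMe) and the side-chain carbon carries kinetically acidic protons, and not the carbon between the two oxygens that a dione or a phenol would offer. Choosing the aldehyde as electrophile also stores in the carbinol the oxidation level that lets ring A aromatize in step 6 without an oxidant.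

**Step 6**
Reactants: 15 3-(benzyloxy)-5-{2-[2-(benzyloxy)phenyl]ethyl}-6-{[4-(benzyloxy)phenyl](hydroxy)methyl}cyclohex-2-en-1-one
Product: 17 5-(benzyloxy)-3-{2-[2-(benzyloxy)phenyl]ethyl}-2-[4-(benzyloxy)benzyl]phenol, via arylidene dienone 16 (not isolated)
Conditions: TsOH·H2O (10 mol%), 4 Å MS, toluene (0.05 M), 90 °C
Reagents that add atoms: none
Why: acid-catalysed dehydration of the benzylic β-hydroxy ketone to the (E)-arylidene dienone, then isoaromatization (exocyclic-to-endocyclic double-bond migration through the dienol, of the carvone-to-carvacrol type), driven by formation of the benzene ring; the former carbonyl oxygen should emerge as the only free phenol and the benzyl enol ether as an aryl benzyl ether, with all three stereocentres erased.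

**Step 7**
Reactants: 17 5-(benzyloxy)-3-{2-[2-(benzyloxy)phenyl]ethyl}-2-[4-(benzyloxy)benzyl]phenol
Product: 18 5-(benzyloxy)-1-{2-[2-(benzyloxy)phenyl]ethyl}-2-[4-(benzyloxy)benzyl]-3-methoxybenzene
Conditions: MeI, K2CO3, DMF, 40 °C
Reagents that add atoms: iodomethane, CI
Why: Williamson O-methylation of the only free phenol, which places the methyl group on the oxygen next to the benzylated carbon.

**Step 8**
Reactants: 18 5-(benzyloxy)-1-{2-[2-(benzyloxy)phenyl]ethyl}-2-[4-(benzyloxy)benzyl]-3-methoxybenzene
Product: 19 4-[(4-hydroxyphenyl)methyl]-3-[2-(2-hydroxyphenyl)ethyl]-5-methoxyphenol (CNP0289131.0)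
Conditions: H2 (1 atm), 10% Pd/C, EtOAc–MeOH, rt
Reagents that add atoms: none
Why: catalytic hydrogenolysis of the three aryl benzyl ethers in one operation; the diarylmethane and bibenzyl C–C bonds and the aryl methyl ether should be inert to H2/Pd-C at room temperature.

**Compound list**

1 | 1-(benzyloxy)-2-iodobenzene | Ic1ccccc1OCc1ccccc1 | starting material
2 | prop-2-en-1-ol (allyl alcohol) | C=CCO | starting material
3 | 3-[2-(benzyloxy)phenyl]propanal | O=CCCc1ccccc1OCc1ccccc1 | intermediate
4 | 1-(triphenyl-λ5-phosphanylidene)propan-2-one | CC(=O)C=P(c1ccccc1)(c1ccccc1)c1ccccc1 | starting material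
5 | (3E)-6-[2-(benzyloxy)phenyl]hex-3-en-2-one | CC(=O)/C=C/CCc1ccccc1OCc1ccccc1 | intermediate
6 | dimethyl malonate | COC(=O)CC(=O)OC | starting material
7 | Michael adduct (not isolated; sodium enolate in the flask): dimethyl 2-{1-[2-(benzyloxy)phenyl]-5-oxohexan-3-yl}propanedioate, racemic | COC(=O)C(C(=O)OC)C(CCc1ccccc1OCc1ccccc1)CC(C)=O | intermediate
8 | cyclic keto ester (not isolated; sodium enolate in the flask): methyl 6-{2-[2-(benzyloxy)phenyl]ethyl}-2,4-dioxocyclohexane-1-carboxylate, racemic | COC(=O)C1C(=O)CC(=O)CC1CCc1ccccc1OCc1ccccc1 | intermediate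
9 | keto acid (not isolated): 6-{2-[2-(benzyloxy)phenyl]ethyl}-2,4-dioxocyclohexane-1-carboxylic acid, racemic | OC(=O)C1C(=O)CC(=O)CC1CCc1ccccc1OCc1ccccc1 | intermediate
10 | 5-{2-[2-(benzyloxy)phenyl]ethyl}cyclohexane-1,3-dione | O=C1CC(=O)CC(CCc2ccccc2OCc2ccccc2)C1 | intermediate
11 | benzyl alcohol | OCc1ccccc1 | starting material
12 | 3-(benzyloxy)-5-{2-[2-(benzyloxy)phenyl]ethyl}cyclohex-2-en-1-one, racemic | O=C1C=C(OCc2ccccc2)CC(CCc2ccccc2OCc2ccccc2)C1 | intermediate
13 | 4-(benzyloxy)benzaldehyde | O=Cc1ccc(OCc2ccccc2)cc1 | starting material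
14 | lithium dienolate (not isolated): lithium 5-(benzyloxy)-3-{2-[2-(benzyloxy)phenyl]ethyl}cyclohexa-1,5-dien-1-olate, racemic | [Li]OC1=CC(CCc2ccccc2OCc2ccccc2)CC(OCc2ccccc2)=C1 | intermediate
15 | 3-(benzyloxy)-5-{2-[2-(benzyloxy)phenyl]ethyl}-6-{[4-(benzyloxy)phenyl](hydroxy)methyl}cyclohex-2-en-1-one, racemic diastereomer mixture | O=C1C=C(OCc2ccccc2)CC(CCc2ccccc2OCc2ccccc2)C1C(O)c1ccc(OCc2ccccc2)cc1 | intermediate
16 | arylidene dienone (not isolated): (6E)-3-(benzyloxy)-5-{2-[2-(benzyloxy)phenyl]ethyl}-6-{[4-(benzyloxy)phenyl]methylidene}cyclohex-2-en-1-one, racemic | O=C1C=C(OCc2ccccc2)CC(CCc2ccccc2OCc2ccccc2)/C1=C\c1ccc(OCc2ccccc2)cc1 | intermediate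
17 | 5-(benzyloxy)-3-{2-[2-(benzyloxy)phenyl]ethyl}-2-[4-(benzyloxy)benzyl]phenol | Oc1cc(OCc2ccccc2)cc(CCc2ccccc2OCc2ccccc2)c1Cc1ccc(OCc2ccccc2)cc1 | intermediate
18 | 5-(benzyloxy)-1-{2-[2-(benzyloxy)phenyl]ethyl}-2-[4-(benzyloxy)benzyl]-3-methoxybenzene | COc1cc(OCc2ccccc2)cc(CCc2ccccc2OCc2ccccc2)c1Cc1ccc(OCc2ccccc2)cc1 | intermediate
19 | 4-[(4-hydroxyphenyl)methyl]-3-[2-(2-hydroxyphenyl)ethyl]-5-methoxyphenol | COc1cc(O)cc(CCc2ccccc2O)c1Cc1ccc(O)cc1 | target

**Step count**

Total: 8 steps. Longest linear sequence: 8 steps (1 → 19); compounds 2, 4, 6, 11 and 13 are commercial.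

**Steps most likely to fail, with fallbacks**

Step 6. The exocyclic double bond may fail to migrate into the ring under mild acid, so that the reaction stalls at the arylidene stage. The water of dehydration may also hydrolyse the benzyl enol ether before aromatization, which would erase the differentiation of the two oxygens. The fallback sets out from 12 and returns at 17; it forms the C–C bond at the alkane oxidation level and aromatizes oxidatively, so neither dehydration nor isomerization is needed. Dienolate 14 would be alkylated with 4-(benzyloxy)benzyl bromide (LDA, THF–DMPU, −78 → 0 °C; Stork–Danheiser alkylation) to give 3-(benzyloxy)-5-{2-[2-(benzyloxy)phenyl]ethyl}-6-[4-(benzyloxy)benzyl]cyclohex-2-en-1-one F1. A second α′-deprotonation (LDA, −78 °C) and trapping with PhSeBr would give 3-(benzyloxy)-5-{2-[2-(benzyloxy)phenyl]ethyl}-6-[4-(benzyloxy)benzyl]-6-(phenylselanyl)cyclohex-2-en-1-one F2. Oxidation (H2O2, pyridine, CH2Cl2, 0 °C) should give selenoxide syn-elimination into the ring (toward C5–H, cis to selenium) and tautomerization of the dienone to phenol 17.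

Step 3. The γ-enolizable enone may undergo retro-Michael fragmentation or self-condensation under methoxide, ring closure may be incomplete, and the hot acidic decarboxylation may partly cleave the aryl benzyl ether. The fallback sets out from 5 and returns at 10, avoiding malonate and any decarboxylation. Mukaiyama–Michael addition of 1-methoxy-1-(trimethylsilyloxy)ethene to 5 (TiCl4, CH2Cl2, −78 °C) would give methyl 3-{2-[2-(benzyloxy)phenyl]ethyl}-5-oxohexanoate F3. Intramolecular Claisen condensation (t-BuOK, THF, 0 °C → rt; dilute HCl work-up) would then close the ring to dione 10.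

Step 1. β-Hydride elimination may go the wrong way (allylic alcohol products), insertion may be branched, and the product aldehyde may self-condense under the basic conditions. The fallback sets out from 1 and returns at 3, bringing in the three-carbon unit with the aldehyde masked. Negishi coupling of 1 with commercial [2-(1,3-dioxolan-2-yl)ethyl]zinc bromide (Pd(dppf)Cl2, THF, 50 °C) would give 2-{2-[2-(benzyloxy)phenyl]ethyl}-1,3-dioxolane F4. Acetal hydrolysis (1 M HCl, THF, rt) would release aldehyde 3.

**Further compounds**

F1 | step 6 | 3-(benzyloxy)-5-{2-[2-(benzyloxy)phenyl]ethyl}-6-[4-(benzyloxy)benzyl]cyclohex-2-en-1-one (racemic) | O=C1C=C(OCc2ccccc2)CC(CCc2ccccc2OCc2ccccc2)C1Cc1ccc(OCc2ccccc2)cc1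
F2 | step 6 | 3-(benzyloxy)-5-{2-[2-(benzyloxy)phenyl]ethyl}-6-[4-(benzyloxy)benzyl]-6-(phenylselanyl)cyclohex-2-en-1-one (racemic) | O=C1C=C(OCc2ccccc2)CC(CCc2ccccc2OCc2ccccc2)C1(Cc1ccc(OCc2ccccc2)cc1)[Se]c1ccccc1
F3 | step 3 | methyl 3-{2-[2-(benzyloxy)phenyl]ethyl}-5-oxohexanoate (racemic) | COC(=O)CC(CCc1ccccc1OCc1ccccc1)CC(C)=O
F4 | step 1 | 2-{2-[2-(benzyloxy)phenyl]ethyl}-1,3-dioxolane | C1COC(CCc2ccccc2OCc2ccccc2)O1
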